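Locants: C1 = CCl(CH3), C2 = CHCl, C3 = CH2, C4 = CHBr, C5 = C(CH3)(CH=CHBr), C6 = CH2. The retrosynthesis cuts, in order: both C–Cl bonds (cis-dichloride ⇐ C1/C2 epoxide ⇐ C1=C2 alkene), the vinyl C=C (aldehyde + CHBr3), C4–Br (⇐ C4–OH, inversion), and then the ring bonds C3–C4 and C6–C1 together.
Enabling feature: C5 is a neopentane-type carbon, and its three one-carbon arms (C4, C6, vinyl CH) are the three CH2OH groups of CH3C(CH2OH)3. C4 and C2 stand 1,3 on the six-membered ring (aldol spacing) and C6–C1(CH3)–C2 has the spacing of an aldol condensation, so CH3–C1–C2–C3 is butan-2-one.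
Forward: triol → mono-silyl ether → prochiral dial. One L-proline-catalysed aldol/aldol-condensation domino with butanone closes the only ring as a 5-hydroxycyclohex-2-enone. Tosylhydrazone reduction then moves the C=C to C1=C2 and makes C6 a CH2, followed by OH → Br, arm → (E)-bromovinyl, epoxidation and deoxydichlorination.
Stereochemistry: the catalyst fixes C4 (as the R-carbinol) and, by choosing one of two enantiotopic formyl groups, the quaternary C5 in the same event. C4–Br arises by inversion. The axial C5 arm sends the peracid to the opposite face, and both epoxide C–O bonds are replaced with inversion, which puts the cis-dichloride on the face of the bromovinyl group.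

Key step: step 3

Remark: target locants are used for the ring atoms throughout. "Top face" is the ring face that carries the C5 arm (CH2O, CHO or bromovinyl), and "bottom face" is the one that carries the C5 methyl group.

Step 1
Reactants: 1 1,1,1-tris(hydroxymethyl)ethane
Product: 2 2-{[tert-butyl(diphenyl)silyl]oxymethyl}-2-methylpropane-1,3-diol
Conditions: TBDPSCl (1 equiv), 1 (3 equiv), imidazole, DMF, 0 °C to rt
Reagents that add atoms: tert-butyl(chloro)diphenylsilane (TBDPSCl), CC(C)(C)[Si](Cl)(c1ccccc1)c1ccccc1
Why: Silyl ether formation on a triol whose three hydroxyls are homotopic, so only the degree of silylation has to be controlled (excess triol) and no stereocentre arises.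

Step 2
Reactants: 2 2-{[tert-butyl(diphenyl)silyl]oxymethyl}-2-methylpropane-1,3-diol
Product: 3 2-{[tert-butyl(diphenyl)silyl]oxymethyl}-2-methylpropanedial
Conditions: IBX (3 equiv), EtOAc, 80 °C, then filtration
Reagents that add atoms: none
Why: IBX oxidation of both primary neopentylic carbinols; the dial has no α-hydrogen and cannot enolise, and the water-free filtration work-up avoids hydrate formation and deformylation.

Step 3
Reactants: 3 2-{[tert-butyl(diphenyl)silyl]oxymethyl}-2-methylpropanedial; 4 butan-2-one
Product: 6 (4S,5R)-4-{[tert-butyl(diphenyl)silyl]oxymethyl}-5-hydroxy-2,4-dimethylcyclohex-2-en-1-one (OH trans to the silyloxymethyl arm), via keto aldehyde 5 (not isolated)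
Conditions: L-proline (30 mol %), butan-2-one/DMSO 1:4, 4 °C to rt, then 40 °C
Reagents that add atoms: none
Why: Proposed new method: L-proline turns butanone into its less substituted enamine, whose CH2 terminus adds through the usual acid-bridged chair transition state to one formyl group of 3 (C3–C4 bond) to give keto aldehyde 5, and the ethyl-side enamine or enol of 5 then attacks the second formyl group, held as its prolinium ion, after which loss of the amine leaves the C6=C1 enone. The closest known reaction types are the proline-catalysed intermolecular aldol of methyl ketones with α-quaternary aldehydes and the amine-catalysed cyclodehydration that ends a Robinson annulation; their union on a prochiral 2,2-disubstituted malonaldehyde is what is new. The one ring closes in the 6-(enolendo)-exo-trig mode. C4 is set by the catalyst (Re-face attack, R-carbinol, as with pivalaldehyde-type acceptors), and C5 is set in the same transition state by the choice between the two enantiotopic formyl groups, because both the steric arrangement (bulky CH2OTBDPS arm anti to the incoming carbon, flat formyl group beside its path) and the dipole-minimised one (second formyl anti, arm inside, methyl outside) lead to the isomer with OH trans to the arm. Regioselectivity (methyl carbon first, methylene carbon second) follows from the kinetic preference of the proline enamine and from the fact that in 5 only the ethyl CH2 can reach the free formyl group through a six-membered ring, and self-condensation of 3 is excluded since it has no α-hydrogen. The step also needs the C4 hydroxyl to survive, which the nearly neutral medium and the moderate temperature should secure.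

Step 4
Reactants: 6 (4S,5R)-4-{[tert-butyl(diphenyl)silyl]oxymethyl}-5-hydroxy-2,4-dimethylcyclohex-2-en-1-one
Product: 7 N-tosylhydrazone of 6
Conditions: TsNHNH2, MeOH/THF, rt
Reagents that add atoms: p-toluenesulfonyl hydrazide, Cc1ccc(cc1)S(=O)(=O)NN
Why: Hydrazone formation at the only carbonyl group under neutral conditions, which should spare the β-hydroxyl and the silyl ether and touches no stereocentre.

Step 5
Reactants: 7 N-tosylhydrazone of 6
Product: 9 (1R,6S)-6-{[tert-butyl(diphenyl)silyl]oxymethyl}-4,6-dimethylcyclohex-3-en-1-ol, via allylic diazene 8 (not isolated)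
Conditions: catecholborane (2.5 equiv), CHCl3, −10 °C; then NaOAc·3H2O, reflux
Reagents that add atoms: none
Why: Reductive 1,3-transposition of an enone tosylhydrazone: hydride adds to C=N, loss of sulfinate gives allylic diazene 8, and its retro-ene loss of N2 delivers hydrogen to C6 and moves the double bond to C1=C2, as known for 2-methylcyclohexenone-type hydrazones, with C4 and C5 untouched.

Step 6
Reactants: 9 (1R,6S)-6-{[tert-butyl(diphenyl)silyl]oxymethyl}-4,6-dimethylcyclohex-3-en-1-ol
Product: 10 tert-butyl{[(1S,6S)-6-bromo-1,3-dimethylcyclohex-3-en-1-yl]methoxy}diphenylsilane (Br cis to the arm)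
Conditions: CBr4, P(n-C8H17)3, toluene, 70 °C
Reagents that add atoms: carbon tetrabromide, BrC(Br)(Br)Br
Why: Appel-type bromination in which bromide displaces the alkoxyphosphonium group by SN2 with inversion, turning the bottom-face carbinol into the top-face bromide; the electron-rich trialkylphosphine, the non-ionising solvent and heat are the conditions that serve for secondary carbinols next to fully substituted carbons, and silyl ether and alkene are inert to them.

Step 7
Reactants: 10 tert-butyl{[(1S,6S)-6-bromo-1,3-dimethylcyclohex-3-en-1-yl]methoxy}diphenylsilane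
Product: 11 [(1S,6S)-6-bromo-1,3-dimethylcyclohex-3-en-1-yl]methanol
Conditions: HF·pyridine, excess pyridine, THF, 0 °C to rt
Reagents that add atoms: none
Why: Fluoride-driven silyl ether cleavage under buffered acidic conditions, chosen over basic fluoride so that the liberated 1,3-bromo alcohol cannot close to an oxetane and the alkene is not hydrofluorinated; no stereocentre is touched.

Step 8
Reactants: 11 [(1S,6S)-6-bromo-1,3-dimethylcyclohex-3-en-1-yl]methanol
Product: 12 (1S,6S)-6-bromo-1,3-dimethylcyclohex-3-ene-1-carbaldehyde
Conditions: Dess–Martin periodinane, CH2Cl2, 0 °C to rt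
Reagents that add atoms: none
Why: Dess–Martin oxidation of a primary neopentylic carbinol under neutral conditions; the aldehyde has no α-hydrogen, so neither epimerisation at C5 nor E1cB loss of HBr can occur.

Step 9
Reactants: 12 (1S,6S)-6-bromo-1,3-dimethylcyclohex-3-ene-1-carbaldehyde
Product: 13 (4S,5S)-4-bromo-5-[(E)-2-bromoethenyl]-1,5-dimethylcyclohex-1-ene
Conditions: CHBr3, CrBr2 (6 equiv), THF, 0 °C to rt
Reagents that add atoms: bromoform, BrC(Br)Br
Why: Takai olefination, in which the gem-dichromium carbenoid adds to the hindered, non-enolisable aldehyde and elimination gives the (E)-bromoalkene; CrBr2 instead of CrCl2 avoids halogen exchange, and unactivated secondary alkyl bromides are not reduced by divalent chromium in the absence of a cobalt co-catalyst.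

Step 10
Reactants: 13 (4S,5S)-4-bromo-5-[(E)-2-bromoethenyl]-1,5-dimethylcyclohex-1-ene
Product: 14 (1R,3S,4S,6S)-4-bromo-3-[(E)-2-bromoethenyl]-1,3-dimethyl-7-oxabicyclo[4.1.0]heptane (oxygen on the bottom face)
Conditions: mCPBA, CH2Cl2, −10 to 0 °C
Reagents that add atoms: 3-chloroperoxybenzoic acid (mCPBA), OOC(=O)c1cccc(Cl)c1
Why: Prilezhaev epoxidation: the trisubstituted ring alkene is far more nucleophilic than the bromoalkene, and in the favoured half-chair (Br pseudo-equatorial, bromovinyl axial, C5 methyl equatorial) the top face is shielded by the axial bromovinyl group 1,3 to C1, so oxygen should be delivered to the bottom face, which sets C1 and C2.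

Step 11
Reactants: 14 (1R,3S,4S,6S)-4-bromo-3-[(E)-2-bromoethenyl]-1,3-dimethyl-7-oxabicyclo[4.1.0]heptane
Product: 16 (1S,2R,4S,5S)-4-bromo-5-[(E)-2-bromoethenyl]-1,2-dichloro-1,5-dimethylcyclohexane, via chloroalkoxyphosphonium chloride 15 (not isolated)
Conditions: Ph3PCl2 (1.5 equiv), CH2Cl2, 0 °C to reflux
Reagents that add atoms: dichlorotriphenylphosphorane, ClP(Cl)(c1ccccc1)(c1ccccc1)c1ccccc1
Why: Deoxydichlorination of an epoxide with a dihalophosphorane: after P–O activation chloride opens the tertiary C1 from the top face in a trans-diaxial manner (inversion) to 15, and a second chloride displaces Ph3PO at C2 with inversion, so the bottom-face epoxide becomes the top-face cis-dichloride, as cyclohexene oxide gives cis-1,2-dichlorocyclohexane.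

Compound list
1 | 1,1,1-tris(hydroxymethyl)ethane | CC(CO)(CO)CO | starting material
2 | 2-{[tert-butyl(diphenyl)silyl]oxymethyl}-2-methylpropane-1,3-diol | CC(CO)(CO)CO[Si](c1ccccc1)(c1ccccc1)C(C)(C)C | intermediate
3 | 2-{[tert-butyl(diphenyl)silyl]oxymethyl}-2-methylpropanedial | CC(C=O)(C=O)CO[Si](c1ccccc1)(c1ccccc1)C(C)(C)C | intermediate
4 | butan-2-one | CCC(C)=O | starting material
5 | (2S,3R)-2-{[tert-butyl(diphenyl)silyl]oxymethyl}-3-hydroxy-2-methyl-5-oxoheptanal | CCC(=O)C[C@@H](O)[C@](C)(CO[Si](c1ccccc1)(c1ccccc1)C(C)(C)C)C=O | intermediate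
6 | (4S,5R)-4-{[tert-butyl(diphenyl)silyl]oxymethyl}-5-hydroxy-2,4-dimethylcyclohex-2-en-1-one | CC1=C[C@@](C)(CO[Si](c2ccccc2)(c2ccccc2)C(C)(C)C)[C@H](O)CC1=O | intermediate
7 | N-tosylhydrazone of 6 | CC1=C[C@@](C)(CO[Si](c2ccccc2)(c2ccccc2)C(C)(C)C)[C@H](O)CC1=NNS(=O)(=O)c3ccc(C)cc3 | intermediate
8 | allylic diazene (diazenyl group at C2, configuration there without consequence) | CC1=C[C@@](C)(CO[Si](c2ccccc2)(c2ccccc2)C(C)(C)C)[C@H](O)CC1N=N | intermediate
9 | (1R,6S)-6-{[tert-butyl(diphenyl)silyl]oxymethyl}-4,6-dimethylcyclohex-3-en-1-ol | CC1=CC[C@@H](O)[C@](C)(CO[Si](c2ccccc2)(c2ccccc2)C(C)(C)C)C1 | intermediate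
10 | tert-butyl{[(1S,6S)-6-bromo-1,3-dimethylcyclohex-3-en-1-yl]methoxy}diphenylsilane | CC1=CC[C@H](Br)[C@](C)(CO[Si](c2ccccc2)(c2ccccc2)C(C)(C)C)C1 | intermediate
11 | [(1S,6S)-6-bromo-1,3-dimethylcyclohex-3-en-1-yl]methanol | CC1=CC[C@H](Br)[C@](C)(CO)C1 | intermediate
12 | (1S,6S)-6-bromo-1,3-dimethylcyclohex-3-ene-1-carbaldehyde | CC1=CC[C@H](Br)[C@](C)(C=O)C1 | intermediate
13 | (4S,5S)-4-bromo-5-[(E)-2-bromoethenyl]-1,5-dimethylcyclohex-1-ene | CC1=CC[C@H](Br)[C@](C)(/C=C/Br)C1 | intermediate
14 | (1R,3S,4S,6S)-4-bromo-3-[(E)-2-bromoethenyl]-1,3-dimethyl-7-oxabicyclo[4.1.0]heptane | C[C@]12O[C@H]1C[C@H](Br)[C@](C)(/C=C/Br)C2 | intermediate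
15 | chloroalkoxyphosphonium chloride (C1–Cl on the top face, C2–OPPh3 on the bottom face) | C[C@]1(Cl)C[C@@](C)(/C=C/Br)[C@@H](Br)C[C@@H]1O[P+](c2ccccc2)(c3ccccc3)c4ccccc4.[Cl-] | intermediate
16 | (1S,2R,4S,5S)-4-bromo-5-[(E)-2-bromoethenyl]-1,2-dichloro-1,5-dimethylcyclohexane | C[C@]1(Cl)C[C@@](C)(/C=C/Br)[C@@H](Br)C[C@H]1Cl | target

Total step count: 11. Longest linear sequence: 11 steps (from 1).

Steps most likely to fail

Step 3 (new method). The amine may deformylate the dial. The two formyl groups may be poorly discriminated, which would erode diastereomeric and in the end enantiomeric purity. The domino may also stall at the open-chain stage, or the C4 hydroxyl may be lost by E1cB. The fallback uses known chemistry, sets out from 2 and comes back at 5, which is then cyclised separately to 6. It assigns the two selections to two separate agents. Diol 2 is desymmetrised by lipase-catalysed mono-acetylation (Candida antarctica lipase B or a screened alternative, vinyl acetate) to the (S)-monoacetate F1. Dess–Martin oxidation gives the α-quaternary aldehyde F2. The L-proline-catalysed aldol with butanone, a known reaction for this acceptor class, gives the β-hydroxy ketone acetate F3. Mild methanolysis (K2CO3, MeOH, 0 °C) gives the keto diol F4. TEMPO/PhI(OAc)2 oxidises only the primary carbinol to 5, which pyrrolidinium acetate should close to 6.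

Step 6. Substitution at the neopentylic C4 may be too slow. Elimination towards C3, homoallylic participation of the C1=C2 bond (retention or cyclopropane formation) or ionisation with rearrangement could then take over. The fallback sets out from 6 and comes back at 10, and it replaces nucleophilic by electrophilic C–Br bond formation. MsCl/Et3N dehydrates 6 to the cross-conjugated dienone F5. Conjugate borylation (CuCl, NaOt-Bu, Xantphos, B2pin2, MeOH, THF) should take place at the enone arm without α-methyl group and anti to the bulky arm, giving the β-boryl enone F6. TsNHNH2 gives the hydrazone F7. Catecholborane followed by NaOAc·3H2O gives the homoallylic boronic ester F8. Its ate complex with 3,5-bis(trifluoromethyl)phenyllithium is brominated with NBS at −78 °C with inversion to give 10.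

Step 11. The cation-like C1 may lose a proton, giving allylic chloride formation. Full ionisation at C1 may cause loss of inversion, or elimination may occur in the second displacement. The fallback sets out from 14 and comes back at 16. It forms the two C–Cl bonds in separate, individually adjustable steps and changes the leaving group at C2. Anhydrous HCl in Et2O at low temperature opens the epoxide trans-diaxially at C1 to the isolable chlorohydrin F9. Tf2O/pyridine gives the axial triflate F10, and Bu4NCl in toluene displaces it with inversion to give 16.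

Further compounds
F1 | step 3 | (S)-3-{[tert-butyl(diphenyl)silyl]oxy}-2-(hydroxymethyl)-2-methylpropyl acetate | CC(=O)OC[C@@](C)(CO[Si](c1ccccc1)(c1ccccc1)C(C)(C)C)CO
F2 | step 3 | (S)-3-{[tert-butyl(diphenyl)silyl]oxy}-2-formyl-2-methylpropyl acetate | CC(=O)OC[C@@](C)(CO[Si](c1ccccc1)(c1ccccc1)C(C)(C)C)C=O
F3 | step 3 | 2-{[tert-butyl(diphenyl)silyl]oxymethyl}-3-hydroxy-2-methyl-5-oxoheptyl acetate (configured as 5) | CCC(=O)C[C@@H](O)[C@](C)(CO[Si](c1ccccc1)(c1ccccc1)C(C)(C)C)COC(C)=O
F4 | step 3 | 6-{[tert-butyl(diphenyl)silyl]oxymethyl}-5,7-dihydroxy-6-methylheptan-3-one (configured as 5) | CCC(=O)C[C@@H](O)[C@](C)(CO[Si](c1ccccc1)(c1ccccc1)C(C)(C)C)CO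
F5 | step 6 | (S)-4-{[tert-butyl(diphenyl)silyl]oxymethyl}-2,4-dimethylcyclohexa-2,5-dien-1-one | CC1=C[C@@](C)(CO[Si](c2ccccc2)(c2ccccc2)C(C)(C)C)C=CC1=O
F6 | step 6 | 4-{[tert-butyl(diphenyl)silyl]oxymethyl}-2,4-dimethyl-5-(pinacolatoboryl)cyclohex-2-en-1-one (boron trans to the arm) | CC1=C[C@@](C)(CO[Si](c2ccccc2)(c2ccccc2)C(C)(C)C)[C@H](B2OC(C)(C)C(C)(C)O2)CC1=O
F7 | step 6 | N-tosylhydrazone of F6 | CC1=C[C@@](C)(CO[Si](c2ccccc2)(c2ccccc2)C(C)(C)C)[C@H](B2OC(C)(C)C(C)(C)O2)CC1=NNS(=O)(=O)c3ccc(C)cc3
F8 | step 6 | pinacol 6-{[tert-butyl(diphenyl)silyl]oxymethyl}-4,6-dimethylcyclohex-3-en-1-ylboronate (boron trans to the arm) | CC1=CC[C@@H](B2OC(C)(C)C(C)(C)O2)[C@](C)(CO[Si](c2ccccc2)(c2ccccc2)C(C)(C)C)C1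
F9 | step 11 | (1S,2S,4S,5S)-5-bromo-4-[(E)-2-bromoethenyl]-2-chloro-2,4-dimethylcyclohexan-1-ol | C[C@]1(Cl)C[C@@](C)(/C=C/Br)[C@@H](Br)C[C@@H]1O
F10 | step 11 | trifluoromethanesulfonate of F9 | C[C@]1(Cl)C[C@@](C)(/C=C/Br)[C@@H](Br)C[C@@H]1OS(=O)(=O)C(F)(F)F
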